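Retrosynthesis: the C4–Cα bond between the lactone and the side-chain alkene is cut first, then C4a–C4 and O2–C1 of the lactone, which leaves 2,4,5-triacetoxybenzoic acid and methyl (S)-glycidate; the side chain is cut at Cα–Cβ into dimethyl oxalate and tert-butyl acetate.
Enabling feature: ring atoms C1, O2, C3, C4, C4a and C8a of the isochroman-1-one are a benzoic acid (C8a–C1) whose single free ortho C–H is C4a–H (C8 is oxygenated), fused to the CH2–CH–O unit of a glycidic ester.
Forward order: the arene is bought and acetylated; the lactone ring, the only ring made, closes in step 2; C4 is brominated and joined to a Z-enol triflate built in two steps from the two small esters; the tert-butyl ester and then the acetates are removed.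
Stereochemistry: C3 (S) is the epoxide CH of methyl (S)-glycidate and is never broken; C4 (R) is set trans to the C3 ester by substrate control in the coupling; the E alkene comes from the Z-triflate with retention.

Key step: step 2

Assumption: the SMILES is read as the (3S,4R)-trans lactone with an E side-chain alkene; isochroman-1-one numbering is used, Cα is the alkene carbon bound to C4 (it carries CO2Me) and Cβ is the alkene CH (it carries CO2H).

Step 1
Reactants: 1 2,4,5-trihydroxybenzoic acid
Product: 2 2,4,5-triacetoxybenzoic acid
Conditions: Ac2O (5 equiv), H2SO4 (cat.), 60 °C, N2; then H2O, 0 °C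
Reagents that add atoms: acetic anhydride, CC(=O)OC(C)=O
Why: Acid-catalysed O-acetylation esterifies all three phenols, and the aqueous quench hydrolyses any mixed anhydride so that the carboxyl group needed as directing group is returned free.

Step 2
Reactants: 2 2,4,5-triacetoxybenzoic acid; 3 methyl (S)-glycidate (2 equiv)
Product: 5 methyl (3S)-5,6,8-triacetoxy-1-oxoisochroman-3-carboxylate, via hydroxy acid 4 (not isolated)
Conditions: Pd(OAc)2 (5 mol%), N-acetylglycine (10 mol%), KOAc (1 equiv), (CF3)2CHOH, 25–40 °C
Reagents that add atoms: none
Why: Palladium diacetate takes up the carboxylate of 2, and the resulting divalent palladium benzoate breaks the C4a–H bond by concerted metalation–deprotonation (acetate or the N-acetylglycine ligand accepts the proton) to give a five-membered palladacycle, whose aryl–palladium bond attacks the potassium-activated epoxide of 3 at CH2 in a redox-neutral SN2-type opening before proton transfer releases hydroxy acid 4 and divalent palladium. The closest known reaction type is the Pd(OAc)2-catalysed, carboxylate-directed ortho C–H alkylation of benzoic acids with terminal epoxides, which ends in 3-substituted isochroman-1-ones. The single ring closure is the lactonisation of 4 with loss of water, a 6-exo-trig acyl substitution of the C3 hydroxyl on the carboxyl carbon (O2–C1), which should be spontaneous in the acidic fluorinated alcohol. No stereocentre is created: C3 is the epoxide CH of 3, its C–O bond stays intact, and the (S) configuration is carried into 5. Site selectivity rests on the substrate, because the carboxylate can reach only C4a–H (its other ortho carbon, C8, bears an acetoxy group) and the electronically richer C7 lies outside the reach of the directing group. Regioselectivity of the opening rests on the epoxide, since its CH2 is the less hindered carbon and the ester disfavours substitution at the carbon that carries it, so C4a–C4 forms at CH2 only.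

Step 3
Reactants: 5 methyl (3S)-5,6,8-triacetoxy-1-oxoisochroman-3-carboxylate
Product: 6 methyl (3R)-5,6,8-triacetoxy-4-bromo-1-oxoisochroman-3-carboxylate (mixture of C4 epimers; C3 is spatially unchanged and its descriptor changes by priority only)
Conditions: NBS (1.1 equiv), AIBN (5 mol%), PhCF3, 80 °C
Reagents that add atoms: N-bromosuccinimide, O=C1CCC(=O)N1Br
Why: In this Wohl–Ziegler bromination the electrophilic bromine atom should abstract the benzylic C4–H rather than the polarity-mismatched C3–H (flanked by ester and acyloxy oxygen), while the three acetoxy groups suppress ionic ring bromination at C7; both C4 epimers lead to the same radical in step 6.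

Step 4
Reactants: 7 dimethyl oxalate (1.2 equiv); 8 tert-butyl acetate
Product: 9 4-tert-butyl 1-methyl 2-oxobutanedioate
Conditions: LiN(SiMe3)2 (2.1 equiv), THF, −78 °C, 8; then 7, −78 → 0 °C; 1 M HCl
Reagents that add atoms: none
Why: In this crossed Claisen condensation the lithium enolate of 8 can only attack the non-enolisable, highly electrophilic oxalate, and the second equivalent of base stores the product as its enolate, which protects it from further addition.

Step 5
Reactants: 9 4-tert-butyl 1-methyl 2-oxobutanedioate
Product: 10 4-tert-butyl 1-methyl (2Z)-2-{[(trifluoromethyl)sulfonyl]oxy}but-2-enedioate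
Conditions: LiN(SiMe3)2 (1.05 equiv), toluene, −78 °C; Tf2O (1.1 equiv), −78 → 0 °C
Reagents that add atoms: trifluoromethanesulfonic anhydride, O=S(=O)(OS(=O)(=O)C(F)(F)F)C(F)(F)F
Why: O-Triflation of a β-keto ester enolate: in a non-coordinating solvent lithium should bridge the enolate oxygen and the tert-butyl ester carbonyl, so sulfonylation traps the geometry with OTf cis to CO2tBu (Z), which places the two ester groups trans as the target requires.

Step 6
Reactants: 6 methyl (3R)-5,6,8-triacetoxy-4-bromo-1-oxoisochroman-3-carboxylate; 10 4-tert-butyl 1-methyl (2Z)-2-{[(trifluoromethyl)sulfonyl]oxy}but-2-enedioate (1.5 equiv)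
Product: 11 4-tert-butyl 1-methyl (2E)-2-[(3S,4R)-5,6,8-triacetoxy-3-(methoxycarbonyl)-1-oxoisochroman-4-yl]but-2-enedioate
Conditions: NiBr2(diglyme) (10 mol%), 4,4'-di-tert-butyl-2,2'-bipyridine (12 mol%), Mn powder (3 equiv), DMA, 0 °C → rt
Reagents that add atoms: none
Why: Nickel-catalysed reductive cross-electrophile coupling of a secondary benzylic bromide with an alkenyl triflate: zerovalent nickel inserts into the C–OTf bond of 10 with retention of alkene geometry (Z in 10 becomes E in 11 by priority change only), the planar C4 radical formed from 6 by bromine abstraction should be captured by the alkenyl–nickel species on the face anti to the C3 ester, and reductive elimination forms C4–Cα, so C4 is set as (R), trans to C3, under substrate control, with manganese chosen because, unlike zinc, it is not expected to insert directly into the benzylic C–Br bond.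

Step 7
Reactants: 11 4-tert-butyl 1-methyl (2E)-2-[(3S,4R)-5,6,8-triacetoxy-3-(methoxycarbonyl)-1-oxoisochroman-4-yl]but-2-enedioate
Product: 12 (2E)-4-methoxy-4-oxo-3-[(3S,4R)-5,6,8-triacetoxy-3-(methoxycarbonyl)-1-oxoisochroman-4-yl]but-2-enoic acid
Conditions: CF3CO2H/CH2Cl2 (1:3), 0 °C → rt
Reagents that add atoms: none
Why: Acidolysis of the tert-butyl ester through the tert-butyl cation leaves methyl esters, aryl acetates and lactone untouched, and it is placed before deacetylation so that the cation meets an acetoxy-deactivated ring and no free C5 hydroxyl is present to lactonise onto the side-chain ester under acid.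

Step 8
Reactants: 12 (2E)-4-methoxy-4-oxo-3-[(3S,4R)-5,6,8-triacetoxy-3-(methoxycarbonyl)-1-oxoisochroman-4-yl]but-2-enoic acid
Product: 13 (2E)-4-methoxy-4-oxo-3-[(3S,4R)-5,6,8-trihydroxy-3-(methoxycarbonyl)-1-oxoisochroman-4-yl]but-2-enoic acid
Conditions: NH4OAc (10 equiv), degassed MeOH, 25 °C, Ar; then 0.5 M HCl, EtOAc
Reagents that add atoms: none
Why: Ammonium acetate-mediated methanolysis (transesterification) should cleave only the three aryl acetates, which are far better acyl donors than the methyl esters or the benzoate-type lactone, under near-neutral conditions that should neither epimerise C4 nor shift the double bond, while methanol as solvent makes any exchange at the methyl esters degenerate and would reopen any aryl lactone formed by the C5 hydroxyl.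

Compound list
1 | 2,4,5-trihydroxybenzoic acid | O=C(O)c1cc(O)c(O)cc1O | starting material
2 | 2,4,5-triacetoxybenzoic acid | CC(=O)Oc1cc(OC(C)=O)c(OC(C)=O)cc1C(=O)O | intermediate
3 | methyl (S)-glycidate, methyl (2S)-oxirane-2-carboxylate | C1O[C@@H]1C(=O)OC | starting material
4 | 3,4,6-triacetoxy-2-[(2S)-2-hydroxy-3-methoxy-3-oxopropyl]benzoic acid (hydroxy acid) | COC(=O)[C@@H](O)Cc1c(OC(C)=O)c(OC(C)=O)cc(OC(C)=O)c1C(=O)O | intermediate (not isolated)
5 | methyl (3S)-5,6,8-triacetoxy-1-oxoisochroman-3-carboxylate | COC(=O)[C@@H]1Cc2c(OC(C)=O)c(OC(C)=O)cc(OC(C)=O)c2C(=O)O1 | intermediate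
6 | methyl (3R)-5,6,8-triacetoxy-4-bromo-1-oxoisochroman-3-carboxylate, C4 epimer mixture | COC(=O)[C@@H]1C(Br)c2c(OC(C)=O)c(OC(C)=O)cc(OC(C)=O)c2C(=O)O1 | intermediate
7 | dimethyl oxalate | COC(=O)C(=O)OC | starting material
8 | tert-butyl acetate | CC(=O)OC(C)(C)C | starting material
9 | 4-tert-butyl 1-methyl 2-oxobutanedioate | COC(=O)C(=O)CC(=O)OC(C)(C)C | intermediate
10 | 4-tert-butyl 1-methyl (2Z)-2-{[(trifluoromethyl)sulfonyl]oxy}but-2-enedioate | COC(=O)/C(OS(=O)(=O)C(F)(F)F)=C/C(=O)OC(C)(C)C | intermediate
11 | 4-tert-butyl 1-methyl (2E)-2-[(3S,4R)-5,6,8-triacetoxy-3-(methoxycarbonyl)-1-oxoisochroman-4-yl]but-2-enedioate | COC(=O)/C(=C/C(=O)OC(C)(C)C)[C@H]1c2c(OC(C)=O)c(OC(C)=O)cc(OC(C)=O)c2C(=O)O[C@@H]1C(=O)OC | intermediate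
12 | (2E)-4-methoxy-4-oxo-3-[(3S,4R)-5,6,8-triacetoxy-3-(methoxycarbonyl)-1-oxoisochroman-4-yl]but-2-enoic acid | COC(=O)/C(=C/C(=O)O)[C@H]1c2c(OC(C)=O)c(OC(C)=O)cc(OC(C)=O)c2C(=O)O[C@@H]1C(=O)OC | intermediate
13 | (2E)-4-methoxy-4-oxo-3-[(3S,4R)-5,6,8-trihydroxy-3-(methoxycarbonyl)-1-oxoisochroman-4-yl]but-2-enoic acid | COC(=O)/C(=C/C(=O)O)[C@H]1c2c(O)c(O)cc(O)c2C(=O)O[C@@H]1C(=O)OC | target

Total step count: 8. Longest linear sequence: 6 steps (steps 1, 2, 3, 6, 7, 8); steps 4 and 5 form the side branch.

Steps most likely to fail

Step 6. What may go wrong: two-electron reduction of the vicinal bromide and acyloxy pair of 6 (at manganese or at a C4–nickel species) with expulsion of the lactone carboxylate and ring opening; loss of HBr to the isocoumarin; capture of the C4 radical on the wrong face or its addition to the electron-poor alkene; scrambling of alkene geometry at the alkenyl–nickel stage. The fallback is a radical conjugate addition followed by elimination, which never places a metal on C4, and it sets out from 6. Crossed Claisen condensation of methyl acetate with di-tert-butyl oxalate (LiN(SiMe3)2, THF, −78 °C) should give 1-tert-butyl 4-methyl 2-oxobutanedioate F1, whose enol is acetylated (Ac2O, Et3N, DMAP, CH2Cl2) to 1-tert-butyl 4-methyl (2Z)-2-acetoxybut-2-enedioate F2; either alkene isomer serves. Under silane chain conditions ((Me3Si)3SiH, AIBN, PhCF3, 80 °C, excess F2) the C4 radical from 6 should add in a Giese addition to the CH carbon of F2 that carries CO2Me, because only this attack leaves a captodative radical flanked by acetoxy and the tert-butyl ester, and it should do so anti to the C3 ester. Hydrogen transfer then gives 1-tert-butyl 4-methyl 2-acetoxy-3-[(3S,4S)-5,6,8-triacetoxy-3-(methoxycarbonyl)-1-oxoisochroman-4-yl]butanedioate F3 (ring trans, the C4 descriptor differs from that of 11 by priority only; the two side-chain centres are a mixture and are removed next). DBU (CH2Cl2, 0 °C) should eliminate acetic acid by an E1cB path to the alkene, the E isomer with the ester groups apart being expected to prevail, and the route is rejoined at 11.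

Step 2. What may go wrong: slow cleavage of C4a–H, which lies between the carboxyl group and an acetoxy group, and slow opening of the electron-poor epoxide by the palladacycle, so that O-alkylation of carboxylate or acetate by 3 takes over. The fallback separates C–H functionalisation from C–C bond formation and sets out from 2. Pd(OAc)2-catalysed, carboxylate-directed ortho-iodination (PhI(OAc)2, I2, DMF, 60 °C) needs only a transient palladacycle and a small, very reactive electrophile and should give 3,4,6-triacetoxy-2-iodobenzoic acid F4. Me3SiCHN2 (toluene/MeOH, 0 °C) converts it into methyl 3,4,6-triacetoxy-2-iodobenzoate F5. Nickel-catalysed reductive coupling of F5 with 3 under iodide co-catalysis (NiBr2(diglyme), 4,4'-di-tert-butyl-2,2'-bipyridine, NaI, Et3N·HCl, Mn powder, DMPU, rt) proceeds through the iodohydrin that iodide forms at the CH2 of 3; its primary radical is arylated, which should give methyl 3,4,6-triacetoxy-2-[(2S)-2-hydroxy-3-methoxy-3-oxopropyl]benzoate F6 without touching the stereocentre. TsOH (toluene, 80 °C) lactonises F6 with loss of methanol, and the route is rejoined at 5.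

Step 3. What may go wrong: hydrogen abstraction at C3 instead of C4, ionic bromination of the ring at C7, or loss of HBr from 6 to the isocoumarin, which erases C3. The fallback is a direct benzylic C–H alkenylation that needs no bromide; it sets out from 5 and uses triflate 10. Under combined photochemical hydrogen-atom transfer and nickel catalysis ((Bu4N)4[W10O32] (2 mol%), NiBr2(diglyme) (10 mol%), 4,4'-di-tert-butyl-2,2'-bipyridine, K2HPO4, MeCN, 390 nm light, rt) excited decatungstate should abstract the benzylic C4–H, and the nickel cycle that has inserted into the C–OTf bond of 10 should capture the C4 radical anti to the C3 ester and form C4–Cα. The route is rejoined at 11, with steps 3 and 6 both replaced and no new compound made (none, F0).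

Further compounds
F1 | step 6 | 1-tert-butyl 4-methyl 2-oxobutanedioate | COC(=O)CC(=O)C(=O)OC(C)(C)C
F2 | step 6 | 1-tert-butyl 4-methyl (2Z)-2-acetoxybut-2-enedioate | COC(=O)/C=C(\OC(C)=O)C(=O)OC(C)(C)C
F3 | step 6 | 1-tert-butyl 4-methyl 2-acetoxy-3-[(3S,4S)-5,6,8-triacetoxy-3-(methoxycarbonyl)-1-oxoisochroman-4-yl]butanedioate | COC(=O)C(C(OC(C)=O)C(=O)OC(C)(C)C)[C@H]1c2c(OC(C)=O)c(OC(C)=O)cc(OC(C)=O)c2C(=O)O[C@@H]1C(=O)OC
F4 | step 2 | 3,4,6-triacetoxy-2-iodobenzoic acid | CC(=O)Oc1cc(OC(C)=O)c(OC(C)=O)c(I)c1C(=O)O
F5 | step 2 | methyl 3,4,6-triacetoxy-2-iodobenzoate | COC(=O)c1c(I)c(OC(C)=O)c(OC(C)=O)cc1OC(C)=O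
F6 | step 2 | methyl 3,4,6-triacetoxy-2-[(2S)-2-hydroxy-3-methoxy-3-oxopropyl]benzoate | COC(=O)[C@@H](O)Cc1c(OC(C)=O)c(OC(C)=O)cc(OC(C)=O)c1C(=O)OC
F0 | step 3 | none | none
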